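**Strategy.** The synthesis rests on disconnecting the C6–C7 bond shared by the ten-membered carbocycle and the lactone. The O6–C6–C7–C11(=C13H2)–C12(=O) array of the α-methylene-γ-butyrolactone is the retron of a carbonyl allylation by a 2-(bromomethyl)acrylate. An open-chain C6 aldehyde carrying the 4,5-epoxide, the (Z)-C1=C10 alkene, the protected C8 and C15 oxygens and a C7=C11(CO2Me)–C13H2Br terminus is therefore cyclised with CrCl2 (intramolecular Nozaki–Hiyama–Kishi allylation). One operation forms C6–C7, closes the ten-membered ring, sets C6 and C7, moves the alkene to C11=C13 and, by acyl transfer from the C12 ester to O6, closes the trans-fused lactone. Acylation of O8 and desilylation complete the route.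

Key step: step 13

Remark on the chemistry: germacrane numbering is used throughout (C4/C5 epoxide, C6 lactone carbinol, C7 its neighbour bearing C11, C8 acyloxy carbon, C14 = CH3 on C10, C15 = CH2O on C4); the target is (4S,5R,6S,7R,8R) with a (Z)-C1=C10 alkene and an (E) side-chain alkene.

**Step 1**
Reactants: 1 (S)-glycidol
Product: 2 (2R)-pent-4-yne-1,2-diol
Conditions: LiC≡CH·H2NCH2CH2NH2 (3 equiv), DMSO, 0 °C to rt
Reagents that add atoms: lithium acetylide–ethylenediamine complex, [Li]C#C.NCCN
Why: SN2 opening of the terminal epoxide carbon by the acetylide (epoxide alkynylation) leaves the carbinol stereocentre untouched, so the glycidol centre becomes C8 with the required R configuration, and the degenerate Payne rearrangement of the glycidol alkoxide cannot erode it.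

**Step 2**
Reactants: 2 (2R)-pent-4-yne-1,2-diol
Product: 5 (2R,4Z)-5-iodo-4-methylpent-4-ene-1,2-diol, via E-alkenylalane 3 (not isolated), via cyclic Z-alkenylalane 4 (not isolated)
Conditions: Me3Al (4 equiv), Cp2ZrCl2 (0.25 equiv), ClCH2CH2Cl, 0 °C to rt; AlCl3 (0.1 equiv), 50 °C; then I2, THF, −30 to 0 °C
Reagents that add atoms: trimethylaluminium, C[Al](C)C; iodine, [I][I]
Why: Zirconium-catalysed methylalumination of the terminal alkyne (Negishi carboalumination) puts CH3 on the internal carbon, the homopropargylic aluminium alkoxide then drives the chelation-controlled E-to-Z isomerisation of the alkenylalane (anti-carbometalation of homopropargylic alcohols), and iodinolysis with retention should give the (Z)-vinyl iodide that fixes the C1=C10 geometry.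

**Step 3**
Reactants: 5 (2R,4Z)-5-iodo-4-methylpent-4-ene-1,2-diol
Product: 6 (2R,4Z)-5-iodo-4-methyl-1,2-bis(triethylsilyloxy)pent-4-ene
Conditions: TESCl (2.5 equiv), imidazole, DMAP (cat.), CH2Cl2, 0 °C to rt
Reagents that add atoms: chlorotriethylsilane, CC[Si](Cl)(CC)CC
Why: Standard silyl ether formation on both hydroxyls prepares the primary/secondary differentiation used in the next step.

**Step 4**
Reactants: 6 (2R,4Z)-5-iodo-4-methyl-1,2-bis(triethylsilyloxy)pent-4-ene
Product: 7 (2R,4Z)-5-iodo-4-methyl-2-(triethylsilyloxy)pent-4-enal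
Conditions: (COCl)2, DMSO, CH2Cl2, −78 to −30 °C; then Et3N, −78 °C to rt
Reagents that add atoms: none
Why: Under Swern conditions a primary triethylsilyl ether is cleaved and oxidised to the aldehyde while a secondary one is inert (selective Swern oxidation of primary TES ethers), and the low temperature should preserve the α-silyloxy stereocentre.

**Step 5**
Reactants: 7 (2R,4Z)-5-iodo-4-methyl-2-(triethylsilyloxy)pent-4-enal; 8 methyl acrylate
Product: 9 methyl (3RS,4R,6Z)-3-hydroxy-7-iodo-6-methyl-2-methylidene-4-(triethylsilyloxy)hept-6-enoate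
Conditions: methyl acrylate (neat, excess), DABCO (1 equiv), rt
Reagents that add atoms: none
Why: The Morita–Baylis–Hillman reaction of the activated α-silyloxy aldehyde installs C11–C13 and the C7–C11 bond; the new carbinol centre forms as an epimer mixture that is irrelevant because it becomes sp2 in step 11.

**Step 6**
Reactants: 10 tert-butyldimethyl(prop-2-yn-1-yloxy)silane
Product: 12 methyl 4-(tert-butyldimethylsilyloxy)but-2-ynoate, via lithium acetylide 11 (not isolated)
Conditions: n-BuLi, THF, −78 °C; then ClCO2Me, −78 to 0 °C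
Reagents that add atoms: methyl chloroformate, COC(=O)Cl
Why: Deprotonation of the terminal alkyne and C-acylation of the acetylide with a chloroformate is the standard ynoate synthesis.

**Step 7**
Reactants: 12 methyl 4-(tert-butyldimethylsilyloxy)but-2-ynoate
Product: 14 methyl (2Z)-3-[(tert-butyldimethylsilyloxy)methyl]penta-2,4-dienoate, via alkenylcopper 13 (not isolated)
Conditions: CH2=CHMgBr, CuBr·SMe2 (1:1), THF, −78 °C; then AcOH, −78 °C
Reagents that add atoms: vinylmagnesium bromide, C=C[Mg]Br
Why: syn-Carbocupration of the ynoate by vinylcopper and cold protonation of the alkenylcopper with retention place the vinyl group trans and the CH2OTBS group cis to the ester, the C4=C5 geometry that later becomes the trans-epoxide.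

**Step 8**
Reactants: 14 methyl (2Z)-3-[(tert-butyldimethylsilyloxy)methyl]penta-2,4-dienoate
Product: 15 (2Z)-3-[(tert-butyldimethylsilyloxy)methyl]penta-2,4-dien-1-ol
Conditions: iBu2AlH (2.2 equiv), CH2Cl2, −78 °C; Rochelle salt work-up
Reagents that add atoms: none
Why: 1,2-Reduction of the dienoate by the aluminium hydride gives the allylic alcohol needed for directed epoxidation without changing the alkene geometry or the silyl ether.

**Step 9**
Reactants: 15 (2Z)-3-[(tert-butyldimethylsilyloxy)methyl]penta-2,4-dien-1-ol; 9 methyl (3RS,4R,6Z)-3-hydroxy-7-iodo-6-methyl-2-methylidene-4-(triethylsilyloxy)hept-6-enoate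
Product: 17 methyl (3RS,4R,6Z,10Z)-10-[(tert-butyldimethylsilyloxy)methyl]-3,12-dihydroxy-6-methyl-2-methylidene-4-(triethylsilyloxy)dodeca-6,10-dienoate, via bis-9-BBN adduct 16 (not isolated)
Conditions: 15, 9-BBN-H (2.2 equiv), THF, 0 °C to rt; then 9, Pd(dppf)Cl2 (10 mol%), AsPh3, Cs2CO3, DMF/H2O, rt
Reagents that add atoms: none
Why: 9-BBN adds anti-Markovnikov to the monosubstituted vinyl group of the diene (the trisubstituted alkene is inert and the hydroxyl is masked as its borinate), and B-alkyl Suzuki–Miyaura coupling with the vinyl iodide should form C1–C2 with retention of the Z geometry.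

**Step 10**
Reactants: 17 methyl (3RS,4R,6Z,10Z)-10-[(tert-butyldimethylsilyloxy)methyl]-3,12-dihydroxy-6-methyl-2-methylidene-4-(triethylsilyloxy)dodeca-6,10-dienoate
Product: 18 methyl (3RS,4R,6Z)-9-[(2S,3R)-2-[(tert-butyldimethylsilyloxy)methyl]-3-(hydroxymethyl)oxiran-2-yl]-3-hydroxy-6-methyl-2-methylidene-4-(triethylsilyloxy)non-6-enoate
Conditions: Ti(OiPr)4 (1.2 equiv), D-(−)-diethyl tartrate (1.5 equiv), t-BuOOH, 4 Å molecular sieves, CH2Cl2, −20 °C
Reagents that add atoms: tert-butyl hydroperoxide, CC(C)(C)OO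
Why: Sharpless asymmetric epoxidation of the primary allylic alcohol with the D-(−)-tartrate complex should deliver oxygen to the face that gives the (4S,5R) epoxide under reagent control, while the electron-poor acrylate and the isolated C1=C10 alkene do not react.

**Step 11**
Reactants: 18 methyl (3RS,4R,6Z)-9-[(2S,3R)-2-[(tert-butyldimethylsilyloxy)methyl]-3-(hydroxymethyl)oxiran-2-yl]-3-hydroxy-6-methyl-2-methylidene-4-(triethylsilyloxy)non-6-enoate
Product: 19 methyl (2Z,4R,6Z)-2-(bromomethyl)-9-[(2S,3R)-2-[(tert-butyldimethylsilyloxy)methyl]-3-(hydroxymethyl)oxiran-2-yl]-6-methyl-4-(triethylsilyloxy)nona-2,6-dienoate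
Conditions: NBS, Me2S, CH2Cl2, −20 to 0 °C
Reagents that add atoms: N-bromosuccinimide, O=C1CCC(=O)N1Br
Why: The Corey–Kim reagent converts allylic alcohols into bromides under neutral conditions and spares the primary epoxy alcohol (no longer allylic after step 10); on the Morita–Baylis–Hillman alcohol bromide attacks in the SN2′ sense to give the more stable (Z)-2-(bromomethyl)enoate.

**Step 12**
Reactants: 19 methyl (2Z,4R,6Z)-2-(bromomethyl)-9-[(2S,3R)-2-[(tert-butyldimethylsilyloxy)methyl]-3-(hydroxymethyl)oxiran-2-yl]-6-methyl-4-(triethylsilyloxy)nona-2,6-dienoate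
Product: 20 methyl (2Z,4R,6Z)-2-(bromomethyl)-9-[(2S,3S)-2-[(tert-butyldimethylsilyloxy)methyl]-3-formyloxiran-2-yl]-6-methyl-4-(triethylsilyloxy)nona-2,6-dienoate
Conditions: Dess–Martin periodinane, NaHCO3, CH2Cl2, 0 °C to rt; used at once
Reagents that add atoms: none
Why: Buffered Dess–Martin oxidation gives the labile α,β-epoxy aldehyde under near-neutral conditions that the allylic bromide, enoate and silyl ethers tolerate.

**Step 13**
Reactants: 20 methyl (2Z,4R,6Z)-2-(bromomethyl)-9-[(2S,3S)-2-[(tert-butyldimethylsilyloxy)methyl]-3-formyloxiran-2-yl]-6-methyl-4-(triethylsilyloxy)nona-2,6-dienoate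
Product: 23 (1(10)Z)-15-(tert-butyldimethylsilyloxy)-4α,5β-epoxy-8β-(triethylsilyloxy)germacra-1(10),11(13)-dien-12,6α-olide, via allylchromium 21 (not isolated), via seco hydroxy ester 22 (not isolated)
Conditions: CrCl2 (10 equiv), DMF, slow addition of 20 to 2 mM, rt then 40 °C; aq. NH4Cl
Reagents that add atoms: none
Why: CrCl2 reduces the allylic bromide to a nucleophilic allylchromium species (trivalent chromium) that attacks the C6 aldehyde through its γ-carbon C7 in a closed six-membered transition state; this is the intramolecular Nozaki–Hiyama–Kishi (chromium Barbier) allylation of an aldehyde by a 2-(bromomethyl)acrylate, a known way to close ten-membered germacranolide rings onto a C6 epoxy aldehyde. The C6–C7 bond closes the ten-membered carbocycle with transposition of the alkene to C11=C13, and the chromium alkoxide on O6 then attacks the C12 methyl ester (5-exo-trig) to close the α-methylene-γ-butyrolactone. C6 and C7 are set together: the chair with C5 and C8 both pseudo-equatorial, open to the allylchromium after E/Z equilibration, should give the 6,7-anti adduct and hence the trans-fused lactone. The aldehyde face is expected to be fixed by the rigid trans-epoxide, the new bond forming anti to the C5–O bond with C5–H turned toward the carbonyl oxygen, an arrangement the tether through the (Z)-C1=C10 alkene can span; the allyl face is expected to be fixed by the C8 stereocentre, whose triethylsilyloxy group points away from the forming ring. The step needs selective metalation of the allylic bromide beside epoxide, enoate and aldehyde (inherent to CrCl2), suppression of oligomerisation (high dilution) and no 1,4-elimination of the C8 oxygen, for which the poor leaving-group ability of the silyl ether is relied on.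

**Step 14**
Reactants: 23 (1(10)Z)-15-(tert-butyldimethylsilyloxy)-4α,5β-epoxy-8β-(triethylsilyloxy)germacra-1(10),11(13)-dien-12,6α-olide
Product: 24 (1(10)Z)-15-(tert-butyldimethylsilyloxy)-4α,5β-epoxy-8β-hydroxygermacra-1(10),11(13)-dien-12,6α-olide
Conditions: HF·pyridine, pyridine (excess), THF, 0 °C
Reagents that add atoms: none
Why: Pyridine-buffered fluoride desilylation should remove the secondary triethylsilyl ether much faster than the hindered primary TBS ether and leave the epoxide closed.

**Step 15**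
Reactants: 25 (tert-butyldimethylsilyloxy)acetaldehyde; 26 ethyl 2-(triphenylphosphoranylidene)propanoate
Product: 27 ethyl (2E)-4-(tert-butyldimethylsilyloxy)-2-methylbut-2-enoate
Conditions: CH2Cl2, rt
Reagents that add atoms: none
Why: Wittig olefination with the stabilised α-methyl ylide gives the (E)-trisubstituted enoate, the geometry of the 4-hydroxytiglate side chain.

**Step 16**
Reactants: 27 ethyl (2E)-4-(tert-butyldimethylsilyloxy)-2-methylbut-2-enoate
Product: 28 (2E)-4-(tert-butyldimethylsilyloxy)-2-methylbut-2-enoic acid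
Conditions: LiOH, THF/H2O, rt; then 1 M HCl to pH 4, 0 °C
Reagents that add atoms: lithium hydroxide, [Li+].[OH-]
Why: Ester saponification leaves the primary TBS ether and the alkene geometry intact.

**Step 17**
Reactants: 28 (2E)-4-(tert-butyldimethylsilyloxy)-2-methylbut-2-enoic acid; 24 (1(10)Z)-15-(tert-butyldimethylsilyloxy)-4α,5β-epoxy-8β-hydroxygermacra-1(10),11(13)-dien-12,6α-olide
Product: 30 (1(10)Z)-15-(tert-butyldimethylsilyloxy)-8β-[(2E)-4-(tert-butyldimethylsilyloxy)-2-methylbut-2-enoyloxy]-4α,5β-epoxygermacra-1(10),11(13)-dien-12,6α-olide, via mixed anhydride 29 (not isolated)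
Conditions: 28, 2,4,6-trichlorobenzoyl chloride, Et3N, toluene, rt; then 24, DMAP, toluene, rt
Reagents that add atoms: none
Why: Yamaguchi esterification through the mixed anhydride and DMAP acylates the hindered secondary C8 hydroxyl with the poorly electrophilic α-methyl enoic acid without touching any stereocentre.

**Step 18**
Reactants: 30 (1(10)Z)-15-(tert-butyldimethylsilyloxy)-8β-[(2E)-4-(tert-butyldimethylsilyloxy)-2-methylbut-2-enoyloxy]-4α,5β-epoxygermacra-1(10),11(13)-dien-12,6α-olide
Product: 31 (1(10)Z)-4α,5β-epoxy-15-hydroxy-8β-[(2E)-4-hydroxy-2-methylbut-2-enoyloxy]germacra-1(10),11(13)-dien-12,6α-olide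
Conditions: HF·pyridine, pyridine, THF, 0 °C to rt
Reagents that add atoms: none
Why: Buffered fluoride desilylation should cleave both primary TBS ethers while the epoxide, the α-methylene lactone and the side-chain ester survive, giving the target.

**Compound list**

1 | (S)-glycidol | OC[C@H]1CO1 | starting material
2 | (2R)-pent-4-yne-1,2-diol | C#CC[C@@H](O)CO | intermediate
3 | E-alkenylalane (syn-methylalumination adduct, both hydroxyls as dimethylaluminium alkoxides) | C[Al](C)/C=C(\C)C[C@@H](O[Al](C)C)CO[Al](C)C | intermediate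
4 | cyclic Z-alkenylalane (six-membered oxa-aluminacycle through O8) | C[Al]1O[C@@H](CO[Al](C)C)CC(C)=C1 | intermediate
5 | (2R,4Z)-5-iodo-4-methylpent-4-ene-1,2-diol | I/C=C(/C)C[C@@H](O)CO | intermediate
6 | (2R,4Z)-5-iodo-4-methyl-1,2-bis(triethylsilyloxy)pent-4-ene | I/C=C(/C)C[C@@H](O[Si](CC)(CC)CC)CO[Si](CC)(CC)CC | intermediate
7 | (2R,4Z)-5-iodo-4-methyl-2-(triethylsilyloxy)pent-4-enal | I/C=C(/C)C[C@@H](O[Si](CC)(CC)CC)C=O | intermediate
8 | methyl acrylate | C=CC(=O)OC | starting material
9 | methyl (3RS,4R,6Z)-3-hydroxy-7-iodo-6-methyl-2-methylidene-4-(triethylsilyloxy)hept-6-enoate | I/C=C(/C)C[C@@H](O[Si](CC)(CC)CC)C(O)C(=C)C(=O)OC | intermediate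
10 | tert-butyldimethyl(prop-2-yn-1-yloxy)silane | C#CCO[Si](C)(C)C(C)(C)C | starting material
11 | lithium acetylide of 10 | [Li]C#CCO[Si](C)(C)C(C)(C)C | intermediate
12 | methyl 4-(tert-butyldimethylsilyloxy)but-2-ynoate | COC(=O)C#CCO[Si](C)(C)C(C)(C)C | intermediate
13 | alkenylcopper from syn-addition of vinylcopper to 12 (Cu on C2, cis to vinyl) | COC(=O)/C([Cu])=C(/C=C)CO[Si](C)(C)C(C)(C)C | intermediate
14 | methyl (2Z)-3-[(tert-butyldimethylsilyloxy)methyl]penta-2,4-dienoate | COC(=O)/C=C(/C=C)CO[Si](C)(C)C(C)(C)C | intermediate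
15 | (2Z)-3-[(tert-butyldimethylsilyloxy)methyl]penta-2,4-dien-1-ol | OC/C=C(/C=C)CO[Si](C)(C)C(C)(C)C | intermediate
16 | bis-9-BBN adduct of 15 (B-alkyl borane at C2, O-borinate at O6) | CC(C)(C)[Si](C)(C)OC/C(CCB1C2CCCC1CCC2)=C\COB1C2CCCC1CCC2 | intermediate
17 | methyl (3RS,4R,6Z,10Z)-10-[(tert-butyldimethylsilyloxy)methyl]-3,12-dihydroxy-6-methyl-2-methylidene-4-(triethylsilyloxy)dodeca-6,10-dienoate | OC/C=C(CO[Si](C)(C)C(C)(C)C)/CC/C=C(/C)C[C@@H](O[Si](CC)(CC)CC)C(O)C(=C)C(=O)OC | intermediate
18 | methyl (3RS,4R,6Z)-9-[(2S,3R)-2-[(tert-butyldimethylsilyloxy)methyl]-3-(hydroxymethyl)oxiran-2-yl]-3-hydroxy-6-methyl-2-methylidene-4-(triethylsilyloxy)non-6-enoate | OC[C@H]1O[C@]1(CO[Si](C)(C)C(C)(C)C)CC/C=C(/C)C[C@@H](O[Si](CC)(CC)CC)C(O)C(=C)C(=O)OC | intermediate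
19 | methyl (2Z,4R,6Z)-2-(bromomethyl)-9-[(2S,3R)-2-[(tert-butyldimethylsilyloxy)methyl]-3-(hydroxymethyl)oxiran-2-yl]-6-methyl-4-(triethylsilyloxy)nona-2,6-dienoate | OC[C@H]1O[C@]1(CO[Si](C)(C)C(C)(C)C)CC/C=C(/C)C[C@@H](O[Si](CC)(CC)CC)/C=C(\CBr)C(=O)OC | intermediate
20 | methyl (2Z,4R,6Z)-2-(bromomethyl)-9-[(2S,3S)-2-[(tert-butyldimethylsilyloxy)methyl]-3-formyloxiran-2-yl]-6-methyl-4-(triethylsilyloxy)nona-2,6-dienoate | O=C[C@H]1O[C@]1(CO[Si](C)(C)C(C)(C)C)CC/C=C(/C)C[C@@H](O[Si](CC)(CC)CC)/C=C(\CBr)C(=O)OC | intermediate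
21 | allylchromium dichloride from 20 (CrCl2 on C13) | O=C[C@H]1O[C@]1(CO[Si](C)(C)C(C)(C)C)CC/C=C(/C)C[C@@H](O[Si](CC)(CC)CC)/C=C(\C[Cr](Cl)Cl)C(=O)OC | intermediate
22 | seco hydroxy ester: ten-membered carbocycle with free C6–OH and methyl 2-propenoate on C7 (configured as in the target at C4–C8; present as its chromium alkoxide) | C=C(C(=O)OC)[C@@H]1[C@H](O[Si](CC)(CC)CC)C/C(C)=C\CC[C@@]2(CO[Si](C)(C)C(C)(C)C)O[C@@H]2[C@H]1O | intermediate
23 | (1(10)Z)-15-(tert-butyldimethylsilyloxy)-4α,5β-epoxy-8β-(triethylsilyloxy)germacra-1(10),11(13)-dien-12,6α-olide | C=C1C(=O)O[C@H]2[C@H]1[C@H](O[Si](CC)(CC)CC)C/C(C)=C\CC[C@@]1(CO[Si](C)(C)C(C)(C)C)O[C@H]21 | intermediate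
24 | (1(10)Z)-15-(tert-butyldimethylsilyloxy)-4α,5β-epoxy-8β-hydroxygermacra-1(10),11(13)-dien-12,6α-olide | C=C1C(=O)O[C@H]2[C@H]1[C@H](O)C/C(C)=C\CC[C@@]1(CO[Si](C)(C)C(C)(C)C)O[C@H]21 | intermediate
25 | (tert-butyldimethylsilyloxy)acetaldehyde | O=CCO[Si](C)(C)C(C)(C)C | starting material
26 | ethyl 2-(triphenylphosphoranylidene)propanoate | CCOC(=O)C(C)=P(c1ccccc1)(c1ccccc1)c1ccccc1 | starting material
27 | ethyl (2E)-4-(tert-butyldimethylsilyloxy)-2-methylbut-2-enoate | CCOC(=O)/C(C)=C/CO[Si](C)(C)C(C)(C)C | intermediate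
28 | (2E)-4-(tert-butyldimethylsilyloxy)-2-methylbut-2-enoic acid | OC(=O)/C(C)=C/CO[Si](C)(C)C(C)(C)C | intermediate
29 | mixed anhydride of 28 with 2,4,6-trichlorobenzoic acid | O=C(OC(=O)c1c(Cl)cc(Cl)cc1Cl)/C(C)=C/CO[Si](C)(C)C(C)(C)C | intermediate
30 | (1(10)Z)-15-(tert-butyldimethylsilyloxy)-8β-[(2E)-4-(tert-butyldimethylsilyloxy)-2-methylbut-2-enoyloxy]-4α,5β-epoxygermacra-1(10),11(13)-dien-12,6α-olide | C=C1C(=O)O[C@H]2[C@H]1[C@H](OC(=O)/C(C)=C/CO[Si](C)(C)C(C)(C)C)C/C(C)=C\CC[C@@]1(CO[Si](C)(C)C(C)(C)C)O[C@H]21 | intermediate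
31 | (1(10)Z)-4α,5β-epoxy-15-hydroxy-8β-[(2E)-4-hydroxy-2-methylbut-2-enoyloxy]germacra-1(10),11(13)-dien-12,6α-olide, (4S,5R,6S,7R,8R) | C=C1C(=O)O[C@H]2[C@H]1[C@H](OC(=O)/C(C)=C/CO)C/C(C)=C\CC[C@@]1(CO)O[C@H]21 | target

**Step count and risks**

Total step count: 18. Longest linear sequence: 13 steps (steps 1–5, 9–14, 17 and 18, from (S)-glycidol).

Three steps most likely to fail:

Step 13 (key step). The closure may select the other aldehyde face: open-chain polar Felkin–Anh control with the (Z)-allylchromium in a chair would lead to the 6-epimeric syn adduct and a cis-fused lactone. It may also lose the C8 oxygen by 1,4-elimination from the allylchromium. The fallback sets out from 20 and comes back at 23. The same cyclisation is run and the (6R)-configured cis-fused lactone, the 6-epimer of 23 F1, is carried forward. LiOH in THF/H2O at 0 °C opens it to the (6R)-hydroxy acid F2, kept as its carboxylate and brought to pH 5 just before use. Mitsunobu lactonisation (PPh3, DIAD, toluene, 0 °C) then closes the lactone with inversion at C6, so that the C6 configuration is set by SN2 displacement and no longer by carbonyl face selection, which gives 23.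

Step 9. The alkenylpalladium intermediate may insert into the acrylate of 9 (Heck-type cyclisation), or the borinate-bearing borane may protodeboronate before transmetalation. The fallback sets out from 15 and 6 and comes back at 19; it joins the fragments before the acrylate exists. Alcohol 15 is protected with 4-methoxybenzyl trichloroacetimidate and catalytic La(OTf)3 as the PMB ether of 15 F3. This is hydroborated with 9-BBN-H to the B-alkyl borane F4 and coupled with 6 (Pd(dppf)Cl2, AsPh3, Cs2CO3, DMF/H2O) to the bis-TES PMB ether F5. Selective Swern oxidation of the primary TES ether gives the α-silyloxy aldehyde F6, and the Morita–Baylis–Hillman reaction with methyl acrylate and DABCO gives the adduct F7. NBS/Me2S converts it into the (Z)-allylic bromide F8, and DDQ in CH2Cl2/pH 7 buffer frees the allylic alcohol F9. Sharpless epoxidation with D-(−)-diethyl tartrate then gives 19.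

Step 11. Chemoselectivity may be lost: the primary epoxy alcohol may be brominated or oxidised, or bromide may open the epoxide. The fallback sets out from 18 and comes back at 20; it reverses the order and bases the selectivity on oxidation. TEMPO (cat.) with PhI(OAc)2 in CH2Cl2 oxidises only the primary alcohol and gives the epoxy aldehyde with the secondary allylic hydroxyl intact F10. MsCl and Et3N at −40 °C give the allylic mesylate F11, and LiBr in THF at 0 °C displaces it in the SN2′ sense to give 20.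

**Further compounds**

F1 | step 13 | (1(10)Z)-15-(tert-butyldimethylsilyloxy)-4α,5β-epoxy-8β-(triethylsilyloxy)germacra-1(10),11(13)-dien-12,6β-olide (6-epimer of 23, cis-fused) | C=C1C(=O)O[C@@H]2[C@H]1[C@H](O[Si](CC)(CC)CC)C/C(C)=C\CC[C@@]1(CO[Si](C)(C)C(C)(C)C)O[C@H]21
F2 | step 13 | (6R)-hydroxy acid from opening of F1 (2-propenoic acid on C7, free C6–OH) | C=C(C(=O)O)[C@@H]1[C@H](O[Si](CC)(CC)CC)C/C(C)=C\CC[C@@]2(CO[Si](C)(C)C(C)(C)C)O[C@@H]2[C@@H]1O
F3 | step 9 | PMB ether of 15 | COc1ccc(COC/C=C(/C=C)CO[Si](C)(C)C(C)(C)C)cc1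
F4 | step 9 | B-alkyl-9-BBN borane from F3 | COc1ccc(COC/C=C(/CCB2C3CCCC2CCC3)CO[Si](C)(C)C(C)(C)C)cc1
F5 | step 9 | coupled bis-TES PMB ether (C6–OPMB, C7–OTES, C8–OTES, C15–OTBS) | COc1ccc(COC/C=C(CO[Si](C)(C)C(C)(C)C)/CC/C=C(/C)C[C@@H](O[Si](CC)(CC)CC)CO[Si](CC)(CC)CC)cc1
F6 | step 9 | C7 aldehyde from F5 | COc1ccc(COC/C=C(CO[Si](C)(C)C(C)(C)C)/CC/C=C(/C)C[C@@H](O[Si](CC)(CC)CC)C=O)cc1
F7 | step 9 | Morita–Baylis–Hillman adduct of F6 (C7 epimers) | COc1ccc(COC/C=C(CO[Si](C)(C)C(C)(C)C)/CC/C=C(/C)C[C@@H](O[Si](CC)(CC)CC)C(O)C(=C)C(=O)OC)cc1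
F8 | step 9 | (Z)-allylic bromide from F7 | COc1ccc(COC/C=C(CO[Si](C)(C)C(C)(C)C)/CC/C=C(/C)C[C@@H](O[Si](CC)(CC)CC)/C=C(\CBr)C(=O)OC)cc1
F9 | step 9 | C6 allylic alcohol from F8 | OC/C=C(CO[Si](C)(C)C(C)(C)C)/CC/C=C(/C)C[C@@H](O[Si](CC)(CC)CC)/C=C(\CBr)C(=O)OC
F10 | step 11 | epoxy aldehyde with free C7 hydroxyl (from 18) | O=C[C@H]1O[C@]1(CO[Si](C)(C)C(C)(C)C)CC/C=C(/C)C[C@@H](O[Si](CC)(CC)CC)C(O)C(=C)C(=O)OC
F11 | step 11 | C7 mesylate of F10 | O=C[C@H]1O[C@]1(CO[Si](C)(C)C(C)(C)C)CC/C=C(/C)C[C@@H](O[Si](CC)(CC)CC)C(OS(C)(=O)=O)C(=C)C(=O)OC
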